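Ring B (cyclopentenone: B1 α-CH, B2 C=O, B3=B4, B5 CHMe) is disconnected as a [2+2+1] retron: acetylene and CO add across the (Z)-propenyl group on C2 of cyclopentane ring A (C1 = C(OH)CH2OAc, C4 = diene-bearing CH). In one operation the key step forms B4–B5, B1–B2 and B2–B3, closes ring B and sets the cis B1/B5 pair. It exploits the tertiary oxygen on C1, three bonds from B1, whose methylthiomethyl sulfide can hold cobalt on the alkene face syn to that oxygen and place the carbonyl at B1. The precursor is ring A carrying this ether, CH2OAc, a (Z)-vinylsilane on C4 and the (Z)-propenyl group on C2.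

Key step: step 12

Remark (numbering): ring A is numbered as the cyclopentane of the target: C1 carries OH and CH2OAc, C2 carries ring B, C4 carries the side chain. Ring B atoms are B1–B5 as defined above.

Remark (stereochemistry read from the target): on ring A the CH2OAc group, the C4 chain and ring B lie on one face and the C1 hydroxyl on the other. On ring B the bond from B1 to ring A and the methyl at B5 are cis. The diene is 2Z,4E.

Remark (design): the sulfide sits on the C1 oxygen because this is the shortest sulfur tether the skeleton allows (four atoms between sulfur and B1) and it comes off under neutral conditions. The lactol is olefinated before the vinylsilane is built so that the Grignard step never meets a masked aldehyde. A methyl ester is used so that the enolate of step 3 is stable.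

Assumption: Cu(OTf)2 with the (S,S)-tert-butyl bis(oxazoline) ligand is taken to give the (2S)-endo adduct of the acryloyl imide (attack anti to the nearer tert-butyl group of the square-planar chelate); if the sense were opposite, the (R,R)-ligand would be used.

Step 1
Reactants: 1 cyclopenta-1,3-diene (freshly cracked); 2 3-acryloyl-1,3-oxazolidin-2-one
Product: 3 3-[(1S,2S,4S)-bicyclo[2.2.1]hept-5-ene-2-carbonyl]-1,3-oxazolidin-2-one
Conditions: Cu(OTf)2 (10 mol %), 2,2'-isopropylidenebis[(4S)-4-tert-butyl-2-oxazoline] (11 mol %), CH2Cl2, −78 °C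
Reagents that add atoms: none
Why: Catalytic enantioselective Diels–Alder reaction; the divalent copper chelate of the s-cis imide exposes one alkene face, so the endo adduct should form with the bridgehead configuration that becomes C2 and C4 of ring A.

Step 2
Reactants: 3 endo imide
Product: 4 methyl (1S,2S,4S)-bicyclo[2.2.1]hept-5-ene-2-carboxylate
Conditions: NaOMe (1.1 equiv), MeOH–THF, 0 °C; NH4Cl
Reagents that add atoms: sodium methoxide, C[O-].[Na+]
Why: Transesterification by exocyclic acyl substitution; any epimerisation at the ester-bearing carbon is harmless because that centre is planarised in step 3.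

Step 3
Reactants: 4 methyl ester
Product: 6 methyl (1S,2R,4S)-2-hydroxybicyclo[2.2.1]hept-5-ene-2-carboxylate (exo-OH), via lithium ester enolate 5 (not isolated)
Conditions: LiN(i-Pr)2, THF, −78 °C; then 2-(benzenesulfonyl)-3-phenyloxaziridine, −78 °C; NH4Cl
Reagents that add atoms: 2-(benzenesulfonyl)-3-phenyloxaziridine, O=S(=O)(N1OC1c1ccccc1)c1ccccc1
Why: Davis enolate hydroxylation; oxygen should be delivered to the exo face of the bicyclic enolate, which sets C1 of ring A with hydroxyl exo and the carboxyl carbon endo.

Step 4
Reactants: 6 hydroxy ester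
Product: 7 (1S,2R,4S)-2-(hydroxymethyl)bicyclo[2.2.1]hept-5-en-2-ol
Conditions: LiAlH4, THF, 0 °C → rt
Reagents that add atoms: none
Why: Hydride reduction of the ester to the primary alcohol; no stereocentre is touched.

Step 5
Reactants: 7 norbornene diol
Product: 10 2,5-dihydroxy-3-oxabicyclo[3.3.0]octane-7-carbaldehyde (cis-fused lactol; free formyl on the carbon that becomes C4 of ring A; anomer mixture), via secondary ozonide 8 (not isolated), via open-chain dialdehyde 9 (not isolated)
Conditions: O3, CH2Cl2, −78 °C; then Me2S, −78 °C → rt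
Reagents that add atoms: ozone, [O-][O+]=O
Why: Ozonolysis with reductive work-up gives the cis-1,3-dialdehyde; the formyl group on C2 is cis-vicinal to CH2OH and should close the cis-fused five-membered lactol in preference to the bridged six-membered ring open to the C4 formyl group, which differentiates the two aldehydes.

Step 6
Reactants: 10 lactol aldehyde
Product: 11 7-ethynyl-3-oxabicyclo[3.3.0]octane-2,5-diol (ethynyl on C4 of ring A)
Conditions: dimethyl (1-diazo-2-oxopropyl)phosphonate (1.1 equiv), K2CO3, MeOH, 0 °C → rt
Reagents that add atoms: dimethyl (1-diazo-2-oxopropyl)phosphonate, COP(=O)(OC)C(=[N+]=[N-])C(C)=O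
Why: Seyferth–Gilbert homologation in the Ohira–Bestmann form; the free aldehyde should react well before the lactol, and the low temperature should outpace epimerisation at C4.

Step 7
Reactants: 11 lactol alkyne
Product: 12 4-ethynyl-1-(hydroxymethyl)-2-[(Z)-prop-1-enyl]cyclopentan-1-ol (ring A numbering; CH2OH, propenyl and ethynyl cis; OH trans)
Conditions: EtPPh3Br (3.5 equiv), KN(SiMe3)2 (3.4 equiv), THF, −78 → 0 °C
Reagents that add atoms: ethyltriphenylphosphonium bromide, CC[P+](c1ccccc1)(c1ccccc1)c1ccccc1.[Br-]
Why: Wittig olefination of the lactol through its hydroxy aldehyde form; the non-stabilised ylide under salt-free conditions should give the (Z)-propenyl group and free the primary alcohol.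

Step 8
Reactants: 12 diol alkyne
Product: 14 tris(trimethylsilyl) derivative of 12 (both oxygens and the alkyne carbon silylated), via trilithium salt 13 (not isolated)
Conditions: n-BuLi (3.3 equiv), THF, −78 → 0 °C; then Me3SiCl (4 equiv), → rt
Reagents that add atoms: chlorotrimethylsilane, C[Si](C)(C)Cl
Why: Deprotonation of both hydroxyls and the terminal alkyne followed by O- and C-silylation; the alkene is inert.

Step 9
Reactants: 14 silylalkyne bis-silyl ether
Product: 17 1-(hydroxymethyl)-2-[(Z)-prop-1-enyl]-4-[(Z)-1-(trimethylsilyl)prop-1-en-2-yl]cyclopentan-1-ol, via alkenylmagnesium bromide 15 (not isolated), via bis-silyl ether 16 (not isolated)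
Conditions: MeMgBr (4 equiv), Ni(acac)2 (10 mol %), Me3Al (10 mol %), THF, rt; NH4Cl, 0 °C; then K2CO3, MeOH, rt
Reagents that add atoms: methylmagnesium bromide, C[Mg]Br
Why: Nickel-catalysed syn carbomagnesiation of a silylalkyne; methyl adds β to silicon and magnesium α on the same side, so prompt protonation should give the (Z)-vinylsilane (C4 cis to Si), and methanolysis removes only the O-silyl groups.

Step 10
Reactants: 17 vinylsilane diol
Product: 18 primary acetate of 17
Conditions: Ac2O (1.1 equiv), pyridine, CH2Cl2, 0 °C
Reagents that add atoms: acetic anhydride, CC(=O)OC(C)=O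
Why: Selective acylation of the primary hydroxyl; the hindered tertiary hydroxyl does not react without an acyl-transfer catalyst.

Step 11
Reactants: 18 acetate with free tertiary alcohol
Product: 19 methylthiomethyl ether of 18 (key-step precursor)
Conditions: DMSO, Ac2O, AcOH, rt, 24–48 h
Reagents that add atoms: dimethyl sulfoxide, CS(C)=O
Why: Pummerer-type methylthiomethylation; the thionium species from DMSO and Ac2O etherifies tertiary alcohols, while acetate, vinylsilane and alkene are inert.

Step 12
Reactants: 19 ring A (Z)-propenyl alkene with methylthiomethyl ether; 20 acetylene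
Product: 22 ring A–ring B cyclopentenone as tertiary methylthiomethyl ether, via hexacarbonyldicobalt ethyne complex 21 (not isolated)
Conditions: Co2(CO)8 (1.2 equiv), HC≡CH (1 atm), toluene, rt, 2 h; then 19, 70 °C, argon; air, sat. aq. NH4Cl
Reagents that add atoms: octacarbonyldicobalt Co2(CO)8 (source of the CO unit), O=C=[Co](=C=O)(=C=O)(=C=O)[Co](=C=O)(=C=O)(=C=O)=C=O
Why: Proposed new method: Co2(CO)8 (zerovalent cobalt) forms the hexacarbonyldicobalt complex of acetylene, the sulfide of 19 displaces one CO and brings the (Z)-alkene to the metal, the alkene inserts suprafacially into a Co–C bond (B4–B5), CO inserts into the Co–B1 bond (B1–B2) and reductive elimination (B2–B3) releases the enone. The closest known reaction type is the sulfide- or amine-directed intermolecular Pauson–Khand reaction of terminal alkenes with the ligand on a homoallylic or bishomoallylic tether; an unstrained internal (Z)-alkene has not been shown to react this way, and the tether here is one atom longer than the bishomoallylic case. Ring B is closed as a cobaltacycle-mediated [2+2+1] annulation whose ring-closing event is the acyl–vinyl reductive elimination. B1 and B5 are both created in the syn insertion, so the (Z)-geometry gives the cis pair, and their absolute sense is fixed by the C2 stereocentre of ring A through the allylic-strain-minimised rotamer (the C2–H bond in the alkene plane toward the methyl group), in which sulfur-bound cobalt can reach only the face syn to the C1 oxygen. The step needs regioselectivity (carbonyl at B1, secured because the alkene carbon nearer the chelating sulfur stays on cobalt and takes up CO), face selectivity (secured by the same chelate) and chemoselectivity over the trisubstituted vinylsilane (secured by its substitution and its distance from sulfur); no base is present, so the cis relationship should survive.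

Step 13
Reactants: 22 methylthiomethyl ether
Product: 23 tertiary alcohol (acetate, (Z)-vinylsilane and cis-enone retained)
Conditions: MeI, NaHCO3, acetone–H2O, 40 °C
Reagents that add atoms: none
Why: S-Methylation to the sulfonium salt and hydrolysis of the resulting hemiacetal should free the tertiary alcohol without base strong enough to epimerise B1.

Step 14
Reactants: 23 vinylsilane
Product: 24 (Z)-alkenyl iodide (C4 of ring A bears (Z)-1-iodoprop-1-en-2-yl)
Conditions: NIS (1.2 equiv), (CF3)2CHOH, 0 °C
Reagents that add atoms: N-iodosuccinimide, O=C1CCC(=O)N1I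
Why: Iododesilylation by ipso substitution through the β-silyl cation, which proceeds with retention in this solvent; the tertiary hydroxyl is trans to the C4 arm and cannot cyclise.

Step 15
Reactants: 25 2-methylbut-3-yn-2-ol
Product: 26 2-hydroperoxy-2-methylbut-3-yne
Conditions: 50% aq. H2O2, H2SO4 (cat.), 0 °C; kept in CH2Cl2 solution
Reagents that add atoms: hydrogen peroxide, OO
Why: Acid-catalysed perhydrolysis of the tertiary propargylic alcohol, a unimolecular substitution through the propargylic cation.

Step 16
Reactants: 26 hydroperoxide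
Product: 27 2-[(2-methoxypropan-2-yl)peroxy]-2-methylbut-3-yne
Conditions: 2-methoxypropene, PPTS (cat.), CH2Cl2, 0 °C
Reagents that add atoms: 2-methoxypropene, C=C(C)OC
Why: Acid-catalysed addition of the hydroperoxide to the enol ether gives the peroxyketal, a protected hydroperoxide that tolerates organometallic steps.

Step 17
Reactants: 27 alkynyl peroxyketal
Product: 28 (E)-tributyl{3-[(2-methoxypropan-2-yl)peroxy]-3-methylbut-1-enyl}stannane
Conditions: Bu3SnH, PdCl2(PPh3)2 (2 mol %), THF, 0 °C → rt
Reagents that add atoms: tributyltin hydride, CCCC[SnH](CCCC)CCCC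
Why: Palladium-catalysed syn hydrostannation; the quaternary propargylic carbon should direct tin to the terminal carbon and give the (E)-alkenylstannane.

Step 18
Reactants: 24 (Z)-alkenyl iodide; 28 (E)-alkenylstannane
Product: 29 (2Z,4E)-dienyl peroxyketal
Conditions: Pd2(dba)3 (5 mol %), AsPh3 (20 mol %), NMP, rt → 40 °C
Reagents that add atoms: none
Why: Stille coupling with retention at both alkenyl carbons should give the (2Z,4E)-diene; the medium is neutral, so B1 is not at risk, and peroxyketals are known to survive zerovalent palladium.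

Step 19
Reactants: 29 peroxyketal
Product: 30 target CNP0204569.1
Conditions: AcOH–THF–H2O (4:2:1), rt
Reagents that add atoms: none
Why: Mild acid hydrolysis of the 2-methoxypropan-2-yl peroxyketal releases the hydroperoxide; acetate, enone and diene are untouched.

Compound list
1 | cyclopenta-1,3-diene | C1C=CC=C1 | starting material
2 | 3-acryloyl-1,3-oxazolidin-2-one | C=CC(=O)N1CCOC1=O | starting material
3 | 3-[(1S,2S,4S)-bicyclo[2.2.1]hept-5-ene-2-carbonyl]-1,3-oxazolidin-2-one | O=C([C@H]1C[C@H]2C=C[C@@H]1C2)N1CCOC1=O | intermediate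
4 | methyl (1S,2S,4S)-bicyclo[2.2.1]hept-5-ene-2-carboxylate | COC(=O)[C@H]1C[C@H]2C=C[C@@H]1C2 | intermediate
5 | lithium enolate of 4 | [Li]OC(OC)=C1C[C@H]2C=C[C@@H]1C2 | intermediate
6 | methyl (1S,2R,4S)-2-hydroxybicyclo[2.2.1]hept-5-ene-2-carboxylate | COC(=O)[C@@]1(O)C[C@H]2C=C[C@@H]1C2 | intermediate
7 | (1S,2R,4S)-2-(hydroxymethyl)bicyclo[2.2.1]hept-5-en-2-ol | OC[C@@]1(O)C[C@H]2C=C[C@@H]1C2 | intermediate
8 | secondary ozonide of 7 (1,2,4-trioxolane on the former alkene carbons) | OC[C@@]1(O)C[C@H]2C3OOC(O3)[C@@H]1C2 | intermediate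
9 | cis-2,4-diformyl-1-(hydroxymethyl)cyclopentan-1-ol (open form) | OC[C@@]1(O)C[C@@H](C=O)C[C@H]1C=O | intermediate
10 | 2,5-dihydroxy-3-oxabicyclo[3.3.0]octane-7-carbaldehyde (cis-fused; the hydroxylated ring-fusion carbon is C1 of ring A, the other ring-fusion carbon is C2, the formyl-bearing carbon is C4) | OC1OC[C@@]2(O)C[C@@H](C=O)C[C@@H]12 | intermediate
11 | 7-ethynyl-3-oxabicyclo[3.3.0]octane-2,5-diol | OC1OC[C@@]2(O)C[C@@H](C#C)C[C@@H]12 | intermediate
12 | 4-ethynyl-1-(hydroxymethyl)-2-[(Z)-prop-1-enyl]cyclopentan-1-ol | OC[C@@]1(O)C[C@@H](C#C)C[C@H]1/C=C\C | intermediate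
13 | trilithium salt of 12 (two alkoxides, one acetylide) | [Li]OC[C@@]1(O[Li])C[C@@H](C#C[Li])C[C@H]1/C=C\C | intermediate
14 | tris(trimethylsilyl) derivative of 12 | C[Si](C)(C)OC[C@@]1(O[Si](C)(C)C)C[C@@H](C#C[Si](C)(C)C)C[C@H]1/C=C\C | intermediate
15 | α-silyl alkenylmagnesium bromide from 14 (methyl and magnesium cis) | C[Si](C)(C)OC[C@@]1(O[Si](C)(C)C)C[C@@H](/C(C)=C(\[Si](C)(C)C)[Mg]Br)C[C@H]1/C=C\C | intermediate
16 | bis(trimethylsilyl) ether of 17 | C[Si](C)(C)OC[C@@]1(O[Si](C)(C)C)C[C@@H](/C(C)=C\[Si](C)(C)C)C[C@H]1/C=C\C | intermediate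
17 | 1-(hydroxymethyl)-2-[(Z)-prop-1-enyl]-4-[(Z)-1-(trimethylsilyl)prop-1-en-2-yl]cyclopentan-1-ol | OC[C@@]1(O)C[C@@H](/C(C)=C\[Si](C)(C)C)C[C@H]1/C=C\C | intermediate
18 | primary acetate of 17 | CC(=O)OC[C@@]1(O)C[C@@H](/C(C)=C\[Si](C)(C)C)C[C@H]1/C=C\C | intermediate
19 | tertiary methylthiomethyl ether of 18 (key-step precursor) | CC(=O)OC[C@@]1(OCSC)C[C@@H](/C(C)=C\[Si](C)(C)C)C[C@H]1/C=C\C | intermediate
20 | acetylene | C#C | starting material
21 | (μ-ethyne)hexacarbonyldicobalt | [CH]12[CH]3[Co]1(=C=O)(=C=O)(=C=O)[Co]23(=C=O)(=C=O)=C=O | intermediate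
22 | ring A–ring B enone with cis-5-methyl-2-oxocyclopent-3-en-1-yl on C2 of ring A, as tertiary methylthiomethyl ether | CC(=O)OC[C@@]1(OCSC)C[C@@H](/C(C)=C\[Si](C)(C)C)C[C@H]1[C@H]1C(=O)C=C[C@H]1C | intermediate
23 | tertiary alcohol from 22 | CC(=O)OC[C@@]1(O)C[C@@H](/C(C)=C\[Si](C)(C)C)C[C@H]1[C@H]1C(=O)C=C[C@H]1C | intermediate
24 | (Z)-alkenyl iodide from 23 | CC(=O)OC[C@@]1(O)C[C@@H](/C(C)=C\I)C[C@H]1[C@H]1C(=O)C=C[C@H]1C | intermediate
25 | 2-methylbut-3-yn-2-ol | CC(C)(O)C#C | starting material
26 | 2-hydroperoxy-2-methylbut-3-yne | CC(C)(OO)C#C | intermediate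
27 | 2-[(2-methoxypropan-2-yl)peroxy]-2-methylbut-3-yne | COC(C)(C)OOC(C)(C)C#C | intermediate
28 | (E)-tributyl{3-[(2-methoxypropan-2-yl)peroxy]-3-methylbut-1-enyl}stannane | CCCC[Sn](CCCC)(CCCC)/C=C/C(C)(C)OOC(C)(C)OC | intermediate
29 | (2Z,4E)-dienyl peroxyketal of the target | CC(=O)OC[C@@]1(O)C[C@@H](/C(C)=C\C=C\C(C)(C)OOC(C)(C)OC)C[C@H]1[C@H]1C(=O)C=C[C@H]1C | intermediate
30 | CNP0204569.1: {1-hydroxy-4-[(2Z,4E)-6-hydroperoxy-6-methylhepta-2,4-dien-2-yl]-2-(cis-5-methyl-2-oxocyclopent-3-en-1-yl)cyclopentyl}methyl acetate | CC(=O)OC[C@@]1(O)C[C@@H](/C(C)=C\C=C\C(C)(C)OO)C[C@H]1[C@H]1C(=O)C=C[C@H]1C | target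

Total step count: 19. Longest linear sequence: 16 steps (steps 1–14, 18, 19); the stannane arm takes 3 steps (15–17).

Steps most likely to fail

1. Step 12. The internal alkene may fail to insert (the cobalt complex decomposes or acetylene oligomerises), or it may insert without chelation and give the other face or regiochemistry. Fallback with known chemistry, setting out from 11 and coming back at 23: lactol 11 would be olefinated with the ylide from [(E)-but-2-enyloxymethyl]triphenylphosphonium chloride and KN(SiMe3)2 to the crotyl enol ether F1, formed as a mixture of enol ether geometries. Heating in toluene (Claisen rearrangement) would give the pent-4-enal, which closes onto the primary hydroxyl as the six-membered lactol F2. The isomer needed has the two new centres anti in the open chain, which becomes the cis B1/B5 pair once ring B is closed; it arises from the (Z)-enol ether through the chair transition state and would be separated from its isomers. Vinylmagnesium bromide would open it to the triol F3. n-BuLi/Me3SiCl would give the persilylated silylalkyne F4. Ring-closing metathesis with the second-generation Grubbs catalyst (H2IMes)(PCy3)Cl2Ru=CHPh would close ring B as the cyclopentenyl silyl ether F5. The methylmagnesiation and O-desilylation of step 9 would then give the triol vinylsilane F6, MnO2 would oxidise the allylic alcohol to the enone diol F7, and Ac2O/pyridine would acetylate the primary hydroxyl to give 23.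

2. Step 9. Carbometalation next to the secondary ring carbon may be slow, and the α-silyl alkenylmagnesium intermediate may equilibrate before protonation, eroding the Z geometry. Fallback, setting out from 11 and coming back at 17: before any other alkene is present, 11 would be silylated on both oxygens and on the alkyne with Me3SiOTf, Et3N and Zn(OTf)2 (cat.) to the tris-silyl lactol F8. 9-Borabicyclo[3.3.1]nonane would add syn with boron β to silicon to give the configurationally stable alkenylborane F9. Suzuki–Miyaura coupling with MeI (Pd(PPh3)4, aq. K3PO4) followed by K2CO3/MeOH would give the lactol (Z)-vinylsilane F10 with retention. The Wittig reaction of step 7 applied to it would give 17.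

3. Step 18. Transmetalation to the hindered (Z)-iodide may be slow, so that protodestannylation or attack of zerovalent palladium on the O–O bond of the stannane wins. Fallback with the roles exchanged, setting out from 24 and 28 and coming back at 29: iodine would convert 28 into the (E)-iodoalkenyl peroxyketal F11, which carries the peroxide on the electrophile and enters the cycle by fast oxidative addition. Me3SnSnMe3 with Pd(PPh3)4 would convert 24 into the alkenyltrimethylstannane F12. Coupling of the two with Pd2(dba)3/AsPh3 would give 29.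

Further compounds
F1 | step 12 | crotyl enol ether from 11 (diol, ethynyl retained) | OC[C@@]1(O)C[C@@H](C#C)C[C@H]1C=COC/C=C/C
F2 | step 12 | six-membered lactol of the Claisen aldehyde (both ring B stereocentres set) | OC1OC[C@@]2(O)C[C@@H](C#C)C[C@H]2[C@@H]1[C@H](C)C=C
F3 | step 12 | triol diene after vinyl addition | OC[C@@]1(O)C[C@@H](C#C)C[C@H]1[C@@H](C(O)C=C)[C@H](C)C=C
F4 | step 12 | persilylated silylalkyne diene | C[Si](C)(C)OC[C@@]1(O[Si](C)(C)C)C[C@@H](C#C[Si](C)(C)C)C[C@H]1[C@@H](C(O[Si](C)(C)C)C=C)[C@H](C)C=C
F5 | step 12 | cyclopentenyl silyl ether after ring-closing metathesis | C[Si](C)(C)OC[C@@]1(O[Si](C)(C)C)C[C@@H](C#C[Si](C)(C)C)C[C@H]1[C@H]1C(O[Si](C)(C)C)C=C[C@H]1C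
F6 | step 12 | triol (Z)-vinylsilane with cyclopentenol ring B | OC[C@@]1(O)C[C@@H](/C(C)=C\[Si](C)(C)C)C[C@H]1[C@H]1C(O)C=C[C@H]1C
F7 | step 12 | enone diol (deacetyl 23) | OC[C@@]1(O)C[C@@H](/C(C)=C\[Si](C)(C)C)C[C@H]1[C@H]1C(=O)C=C[C@H]1C
F8 | step 9 | tris(trimethylsilyl) derivative of lactol 11 | C[Si](C)(C)OC1OC[C@@]2(O[Si](C)(C)C)C[C@@H](C#C[Si](C)(C)C)C[C@@H]12
F9 | step 9 | (Z)-β-silyl alkenyl-9-borabicyclo[3.3.1]nonane | C[Si](C)(C)OC1OC[C@@]2(O[Si](C)(C)C)C[C@@H](/C(B3C4CCCC3CCC4)=C\[Si](C)(C)C)C[C@@H]12
F10 | step 9 | lactol (Z)-vinylsilane | OC1OC[C@@]2(O)C[C@@H](/C(C)=C\[Si](C)(C)C)C[C@@H]12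
F11 | step 18 | (E)-1-iodo-3-[(2-methoxypropan-2-yl)peroxy]-3-methylbut-1-ene | COC(C)(C)OOC(C)(C)/C=C/I
F12 | step 18 | (Z)-alkenyltrimethylstannane from 24 | CC(=O)OC[C@@]1(O)C[C@@H](/C(C)=C\[Sn](C)(C)C)C[C@H]1[C@H]1C(=O)C=C[C@H]1C
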